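**Plan**

1. Retrosynthesis cuts, in this order: the O–benzyl bond; the ring CH2 between the ring-fusion CH and C(CH3)OH (carried as C=O); the ring-fusion bond of the trans-5/7 core (reverse 1,2-shift, C5–C8a back to C4a–C8a) to give an all-cis cis-decalin 4a-ol 5-mesylate; the ester C–O; the oxirane, C5–O, C4–O and C7–CH3 (back to two enones); C1–C8a (Michael) to a p-quinol; the quinol C–O and the acetylenic C–C, leading to 4'-hydroxyacetophenone and 4-methylpent-1-yne.
2. Forward order: side chain, oxidative dearomatisation (ring A as cyclohexadienone), ring B by desymmetrising Michael addition (cis-decalin), decoration of ring A; then ring A contracts to the cyclopentane while ring B grows to the cycloheptane.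
3. Stereochemistry: the amine catalyst sets C4a/C8a. The angular 4a-OH relays the rest: syn epoxidations fix C4–O and C5–O, the 5-OH directs the oxirane, hydride adds to C2 anti to the axial 4-OH, and the stereospecific shift (inversion at C5) gives the trans ring fusion.
4. Enabling feature: a tertiary C4a–OH next to a secondary C5–O on a conformationally locked cis-decalin (isopropyl and C4-methyl equatorial). C5–OMs is then equatorial and antiperiplanar to the ring-fusion bond C4a–C8a, and the CH2 of the target next to C(CH3)OH is the former carbinol carbon C4a.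
5. Decalin locants used below: C1 (isopropyl), C2, C3, C4 (CH3), C4a (OH), C5–C8 (ring A), C8a.

Key step: step 12

Assumption: the sense of induction of the cinchona primary amine in step 4 cannot be predicted with certainty; the quinine-derived catalyst is written, and its quinidine-derived pseudo-enantiomer would be used if the antipode of 6 forms.

**Route**

Step 1
Reactants: 1 4'-hydroxyacetophenone; 2 4-methylpent-1-yne
Product: 3 4-(2-hydroxy-6-methylhept-3-yn-2-yl)phenol (racemic)
Conditions: 2 (3.2 equiv), n-BuLi (3.1 equiv), THF, −78 °C; then 1, LaCl3·2LiCl (30 mol %), −78 °C → rt; aq. NH4Cl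
Reagents that add atoms: none
Why: 1,2-addition of a lithium acetylide to the aryl ketone (one equivalent is consumed as the phenoxide, the lanthanum salt suppresses enolisation); the carbinol centre is racemic and is erased in step 2.

Step 2
Reactants: 3 4-(2-hydroxy-6-methylhept-3-yn-2-yl)phenol
Product: 4 2-(4-hydroxyphenyl)-6-methylhept-2-en-4-one (E/Z mixture)
Conditions: Ph3PAuNTf2 (2 mol %), MeOH (1 equiv), toluene, rt
Reagents that add atoms: none
Why: gold(I)-catalysed Meyer–Schuster rearrangement (1,3-shift of the propargylic oxygen) should give the β-aryl enone; both alkene isomers are usable because they are funnelled in step 4.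

Step 3
Reactants: 4 2-(4-hydroxyphenyl)-6-methylhept-2-en-4-one
Product: 5 4-hydroxy-4-(6-methyl-4-oxohept-2-en-2-yl)cyclohexa-2,5-dien-1-one (E/Z mixture)
Conditions: PhI(OAc)2 (1.1 equiv), MeCN–H2O 4:1, 0 °C
Reagents that add atoms: water, O
Why: hypervalent-iodine oxidative dearomatisation of a para-substituted phenol; water should attack the ipso carbon, because the electron-poor enone side chain does not support a quinone methide, to give the achiral p-quinol.

Step 4
Reactants: 5 4-hydroxy-4-(6-methyl-4-oxohept-2-en-2-yl)cyclohexa-2,5-dien-1-one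
Product: 6 cis-fused 4a-hydroxy-4-methyl-1-(propan-2-yl)-4a,8a-dihydronaphthalene-2,7(1H,8H)-dione (4a-OH and 8a-H cis, 1-isopropyl trans to C8)
Conditions: 9-amino(9-deoxy)epi-quinine (20 mol %), 2-fluorobenzoic acid (40 mol %), toluene, 40 °C
Reagents that add atoms: none
Why: intramolecular Michael addition through a cross-conjugated dienamine of the side-chain ketone, which desymmetrises the cyclohexadienone; the catalyst selects one of the two enantiotopic β-carbons and so sets C4a and C8a, the tether forces the cis ring fusion, the epimerisable C1 should settle with isopropyl pseudo-equatorial, and E/Z enone isomers interconvert through the linear dienamine while only Z can cyclise.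

Step 5
Reactants: 6 cis-fused dienedione
Product: 7 3,4:5,6-diepoxy-4a-hydroxy-4-methyl-1-(propan-2-yl)octahydronaphthalene-2,7-dione (both oxirane oxygens cis to the 4a-OH)
Conditions: t-BuOOH (4 equiv), DBU (2 equiv), CH2Cl2, 0 °C → rt
Reagents that add atoms: tert-butyl hydroperoxide, CC(C)(C)OO
Why: Weitz–Scheffer nucleophilic epoxidation of both enones; the hydrogen-bonding angular 4a-OH, on the convex face of the cis-decalin, should direct both additions syn to itself, which fixes the C4–O and C5–O configurations.

Step 6
Reactants: 7 bis-epoxy diketone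
Product: 8 7-methylidene derivative of 7 (C7=CH2, C2 ketone retained)
Conditions: Ph3PCH3Br (2.5 equiv), KOt-Bu (2.4 equiv), THF, 0 °C; then 7, −40 → 0 °C
Reagents that add atoms: methyltriphenylphosphonium bromide, C[P+](c1ccccc1)(c1ccccc1)c1ccccc1.[Br-]
Why: Wittig methylenation should occur at the C7 ketone (flanked by CH2) and not at the C2 ketone, which is shielded by the adjacent CH–isopropyl; the syn epoxy alcohol geometry cannot undergo Payne migration.

Step 7
Reactants: 8 7-methylidene bis-epoxide
Product: 9 4,4a,5-trihydroxy-4,7-dimethyl-1-(propan-2-yl)-3,4,4a,5,8,8a-hexahydronaphthalen-2(1H)-one (C6=C7 alkene; the three OH groups and 8a-H all cis)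
Conditions: SmI2 (6 equiv), THF–MeOH, −78 °C
Reagents that add atoms: none
Why: single-electron reduction with samarium diiodide: the α,β-epoxy ketone of ring B opens at Cα–O to the β-hydroxy ketone, and the vinyl oxirane of ring A opens at the allylic C6–O with protonation at the terminal CH2 (reductive 1,3-transposition), giving the C6=C7 alkene and the C7 methyl; the C4–O and C5–O bonds are untouched, so the configurations from step 5 are kept.

Step 8
Reactants: 9 triol enone
Product: 10 6,7-epoxide of 9 (oxirane oxygen cis to the 5-OH)
Conditions: VO(acac)2 (5 mol %), t-BuOOH (1.5 equiv), CH2Cl2, 0 °C → rt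
Reagents that add atoms: tert-butyl hydroperoxide, CC(C)(C)OO
Why: vanadium-catalysed hydroxyl-directed epoxidation of the allylic alcohol; oxygen is delivered to the face of the 5-OH (also the face of the 4a-OH), which sets both oxirane carbons.

Step 9
Reactants: 10 epoxy triol
Product: 11 5-O-methanesulfonate of 10
Conditions: MsCl (1.3 equiv), Et3N (2 equiv), CH2Cl2, −30 °C
Reagents that add atoms: methanesulfonyl chloride, CS(=O)(=O)Cl
Why: sulfonylation of the only secondary alcohol; the two tertiary alcohols should not react at −30 °C, and the cold conditions avoid premature rearrangement.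

Step 10
Reactants: 11 hydroxy mesylate ketone
Product: 12 2-alcohol of 11 (2-OH cis to the 4-OH and to the 1-isopropyl group)
Conditions: L-Selectride (3 equiv), THF, −78 °C; AcOH/MeOH quench at −78 °C
Reagents that add atoms: none
Why: the bulky hydride should attack the C2 ketone from the face opposite the axial 4-OH and 8a-H (equatorial attack, the menthone-to-neomenthol sense), giving the axial 2-OH; mesylate and oxirane should be inert at −78 °C.

Step 11
Reactants: 12 hydroxy mesylate alcohol; 13 3-(benzyloxy)-4-methoxybenzoic acid
Product: 14 2-O-[3-(benzyloxy)-4-methoxybenzoyl] ester of 12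
Conditions: 13 (1.5 equiv), DCC (1.6 equiv), DMAP (1 equiv), CH2Cl2, 0 °C → rt
Reagents that add atoms: none
Why: Steglich esterification of the only secondary alcohol; the tertiary alcohols are too hindered to acylate, and the phenol is masked as its benzyl ether.

Step 12
Reactants: 14 cis-decalin 4a-ol 5-mesylate ester
Product: 15 trans-fused hydroazulenone (cyclopentane with the oxirane fused to cycloheptanone; ketone between C(CH3)OH and the ring-fusion CH; aryl ester retained)
Conditions: KHMDS (1.1 equiv), THF, −78 → −20 °C; pH 7 buffer quench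
Reagents that add atoms: none
Why: The C4a alkoxide pushes while the equatorial C5 mesylate leaves and the antiperiplanar ring-fusion bond C4a–C8a migrates to C5 in one concerted 1,2-shift, C4a becoming the ketone. The closest known reaction type is the pinacol-type (semipinacol) rearrangement of cis-glycol monosulfonates that converts hydronaphthalenes into hydroazulenes. The cyclopentane (C5–C6–C7–C8–C8a) arises by contraction of ring A through this 1,2-alkyl shift, and the cycloheptane by the matching one-carbon expansion of ring B (C5 is inserted between C4a and C8a); no ring is closed by cyclisation. C5 is the only stereocentre that changes: it is inverted (new bond anti to the leaving group) while C8a migrates with retention, so the all-cis arrangement of 4a-OH, 5-OMs and 8a-H dictates the trans ring fusion. The step needs migration of C8a in preference to C4 migration, fragmentation or oxirane closure: the chair–chair conformer with isopropyl and the C4 methyl equatorial holds C5–OMs equatorial and anti to C4a–C8a only, and the cis-diol geometry excludes epoxide formation. One equivalent of base at low temperature and a buffered quench should keep the β,γ-epoxy ketone from enolising.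

Step 13
Reactants: 15 hydroazulenone
Product: 16 secondary alcohol from 15 (epimer mixture at the new carbinol)
Conditions: NaBH4 (2 equiv), MeOH–THF, −20 → 0 °C
Reagents that add atoms: none
Why: borohydride reduction directly after the rearrangement removes the base-labile β,γ-epoxy ketone; the new carbinol configuration is irrelevant because this oxygen is removed in step 15, and ester and oxirane should be inert.

Step 14
Reactants: 16 secondary alcohol
Product: 17 O-(imidazol-1-ylthiocarbonyl) derivative of 16
Conditions: 1,1'-thiocarbonyldiimidazole (1.5 equiv), DMAP (0.2 equiv), CH2Cl2, rt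
Reagents that add atoms: 1,1'-thiocarbonyldiimidazole, S=C(n1ccnc1)n1ccnc1
Why: thioacylation of the secondary alcohol (first half of a Barton–McCombie deoxygenation); the neighbouring tertiary alcohol should be too hindered to react at room temperature.

Step 15
Reactants: 17 thiocarbonyl imidazolide
Product: 18 O-benzyl ether of the target
Conditions: Bu3SnH (2 equiv), Et3B (0.2 equiv), air, toluene, rt
Reagents that add atoms: none
Why: Barton–McCombie radical deoxygenation; room-temperature initiation avoids thermal cyclisation onto the tertiary alcohol, and the secondary radical is two bonds away from the oxirane, so it cannot open it.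

Step 16
Reactants: 18 O-benzyl ether of the target
Product: 19 target (CNP0106636.1)
Conditions: H2 (1 atm), 10 % Pd/C, EtOAc, rt
Reagents that add atoms: none
Why: hydrogenolysis of the aryl benzyl ether; the trisubstituted, non-benzylic oxirane and the ester should survive.

**Compound list**

1 | 4'-hydroxyacetophenone | CC(=O)c1ccc(O)cc1 | starting material
2 | 4-methylpent-1-yne | C#CCC(C)C | starting material
3 | 4-(2-hydroxy-6-methylhept-3-yn-2-yl)phenol (racemic) | CC(C)CC#CC(C)(O)c1ccc(O)cc1 | intermediate
4 | 2-(4-hydroxyphenyl)-6-methylhept-2-en-4-one (E/Z mixture) | CC(C)CC(=O)C=C(C)c1ccc(O)cc1 | intermediate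
5 | 4-hydroxy-4-(6-methyl-4-oxohept-2-en-2-yl)cyclohexa-2,5-dien-1-one (E/Z mixture) | CC(C)CC(=O)C=C(C)C1(O)C=CC(=O)C=C1 | intermediate
6 | cis-fused 4a-hydroxy-4-methyl-1-(propan-2-yl)-4a,8a-dihydronaphthalene-2,7(1H,8H)-dione (4a-OH/8a-H cis, isopropyl trans to C8) | O=C1C=C(C)[C@@]2(O)C=CC(=O)C[C@H]2[C@@H]1C(C)C | intermediate
7 | 3,4:5,6-diepoxide of 6, both oxirane oxygens cis to the 4a-OH | O=C1[C@@H]2O[C@]2(C)[C@@]3(O)[C@@H]4O[C@@H]4C(=O)C[C@H]3[C@@H]1C(C)C | intermediate
8 | 7-methylidene derivative of 7 | O=C1[C@@H]2O[C@]2(C)[C@@]3(O)[C@@H]4O[C@@H]4C(=C)C[C@H]3[C@@H]1C(C)C | intermediate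
9 | 4,4a,5-trihydroxy-4,7-dimethyl-1-(propan-2-yl)-3,4,4a,5,8,8a-hexahydronaphthalen-2(1H)-one (all three OH and 8a-H cis) | O=C1C[C@](C)(O)[C@@]2(O)[C@H](O)C=C(C)C[C@H]2[C@@H]1C(C)C | intermediate
10 | 6,7-epoxide of 9 (oxirane cis to 5-OH) | O=C1C[C@](C)(O)[C@@]2(O)[C@H](O)[C@@H]3O[C@]3(C)C[C@H]2[C@@H]1C(C)C | intermediate
11 | 5-O-methanesulfonate of 10 | O=C1C[C@](C)(O)[C@@]2(O)[C@H](OS(C)(=O)=O)[C@@H]3O[C@]3(C)C[C@H]2[C@@H]1C(C)C | intermediate
12 | 2-alcohol of 11 (2-OH cis to 4-OH and to isopropyl) | O[C@@H]1C[C@](C)(O)[C@@]2(O)[C@H](OS(C)(=O)=O)[C@@H]3O[C@]3(C)C[C@H]2[C@@H]1C(C)C | intermediate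
13 | 3-(benzyloxy)-4-methoxybenzoic acid | COc1ccc(C(=O)O)cc1OCc1ccccc1 | starting material
14 | 2-O-[3-(benzyloxy)-4-methoxybenzoyl] ester of 12 | COc1ccc(C(=O)O[C@@H]2C[C@](C)(O)[C@@]3(O)[C@H](OS(C)(=O)=O)[C@@H]4O[C@]4(C)C[C@H]3[C@@H]2C(C)C)cc1OCc1ccccc1 | intermediate
15 | trans-fused epoxy hydroazulenone ester (ketone between C(CH3)OH and ring-fusion CH) | COc1ccc(C(=O)O[C@@H]2C[C@](C)(O)C(=O)[C@H]3[C@@H](C[C@@]4(C)O[C@@H]34)[C@@H]2C(C)C)cc1OCc1ccccc1 | intermediate
16 | secondary alcohol from 15 (epimer mixture at the new carbinol) | COc1ccc(C(=O)O[C@@H]2C[C@](C)(O)C(O)[C@H]3[C@@H](C[C@@]4(C)O[C@@H]34)[C@@H]2C(C)C)cc1OCc1ccccc1 | intermediate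
17 | O-(imidazol-1-ylthiocarbonyl) derivative of 16 | COc1ccc(C(=O)O[C@@H]2C[C@](C)(O)C(OC(=S)n5ccnc5)[C@H]3[C@@H](C[C@@]4(C)O[C@@H]34)[C@@H]2C(C)C)cc1OCc1ccccc1 | intermediate
18 | O-benzyl ether of the target | COc1ccc(C(=O)O[C@@H]2C[C@](C)(O)C[C@H]3[C@@H](C[C@@]4(C)O[C@@H]34)[C@@H]2C(C)C)cc1OCc1ccccc1 | intermediate
19 | target, 3-hydroxy-4-methoxybenzoate of the trans-fused epoxy hydroazulene diol | COc1ccc(C(=O)O[C@@H]2C[C@](C)(O)C[C@H]3[C@@H](C[C@@]4(C)O[C@@H]34)[C@@H]2C(C)C)cc1O | target

Total step count: 16. Longest linear sequence: 16 steps (1 → 19); the acid 13 enters in step 11.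

**Steps most likely to fail**

Step 4. The hindered enone may form the reactive dienamine only slowly, or the catalyst may discriminate poorly between the two enantiotopic dienone carbons, so that enantioselectivity is low. Fallback, from 5 back to 6: 5 would be cyclised with an achiral base (DBU, MeCN, rt, enolate Michael addition), which should give 6 together with the enantiomer of 6 F1. Then 6 and F1 would be separated by preparative chromatography on a chiral stationary phase, which returns the route at 6.

Step 12. The ketone product may enolise and open the adjacent oxirane by E1cB, the aroyl group may shift from O-2 to a neighbouring alkoxide, or alignment may be imperfect so that another bond migrates. Fallback, from 12 to 16: the rearrangement would be run before the esterification. Treatment of 12 with KOt-Bu (2.2 equiv) in THF at −40 °C should give the ring-contracted epoxy dihydroxy ketone F2. Without isolation, F2 would be reduced as it forms by NaBH4/MeOH added to the same flask, giving the ring-contracted epoxy triol F3 as an epimer mixture at the new carbinol. Steglich esterification of F3 with 13 at the less hindered ring carbinol would then give 16; that carbinol lies next to the isopropyl-bearing carbon, whereas the other is neopentyl-like beside C(CH3)OH.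

Step 15. The thiocarbonyl derivative may cyclise onto the neighbouring tertiary alcohol to a cyclic thionocarbonate, which would fragment to the tertiary radical and remove the wrong oxygen. Fallback, from 15 to 18: the tertiary alcohol of 15 would first be masked with N-(trimethylsilyl)imidazole (CH2Cl2, rt; neutral, so the ketone is not enolised) as the trimethylsilyl ether of 15 F4. Reduction of F4 with NaBH4 (EtOH–THF, −20 °C) would give the silyl-protected secondary alcohol F5. Treatment of F5 with 1,1'-thiocarbonyldiimidazole and DMAP would give the silyl-protected thiocarbonyl imidazolide F6, which can no longer cyclise. Bu3SnH, AIBN, toluene, 80 °C would reduce F6 to the trimethylsilyl ether of 18 F7, and TBAF buffered with AcOH would then cleave F7 to 18.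

Further compounds
F1 | step 4 | enantiomer of 6 | O=C1C=C(C)[C@]2(O)C=CC(=O)C[C@@H]2[C@H]1C(C)C
F2 | step 12 | ring-contracted epoxy dihydroxy ketone | O[C@@H]1C[C@](C)(O)C(=O)[C@H]2[C@@H](C[C@@]3(C)O[C@@H]23)[C@@H]1C(C)C
F3 | step 12 | ring-contracted epoxy triol | O[C@@H]1C[C@](C)(O)C(O)[C@H]2[C@@H](C[C@@]3(C)O[C@@H]23)[C@@H]1C(C)C
F4 | step 15 | trimethylsilyl ether of 15 | COc1ccc(C(=O)O[C@@H]2C[C@](C)(O[Si](C)(C)C)C(=O)[C@H]3[C@@H](C[C@@]4(C)O[C@@H]34)[C@@H]2C(C)C)cc1OCc1ccccc1
F5 | step 15 | silyl-protected secondary alcohol | COc1ccc(C(=O)O[C@@H]2C[C@](C)(O[Si](C)(C)C)C(O)[C@H]3[C@@H](C[C@@]4(C)O[C@@H]34)[C@@H]2C(C)C)cc1OCc1ccccc1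
F6 | step 15 | silyl-protected thiocarbonyl imidazolide | COc1ccc(C(=O)O[C@@H]2C[C@](C)(O[Si](C)(C)C)C(OC(=S)n5ccnc5)[C@H]3[C@@H](C[C@@]4(C)O[C@@H]34)[C@@H]2C(C)C)cc1OCc1ccccc1
F7 | step 15 | trimethylsilyl ether of 18 | COc1ccc(C(=O)O[C@@H]2C[C@](C)(O[Si](C)(C)C)C[C@H]3[C@@H](C[C@@]4(C)O[C@@H]34)[C@@H]2C(C)C)cc1OCc1ccccc1
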